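**Plan**

- Retrosynthesis: the two acetates and the phenol O–H are unmasked last. The C5–O bond is cut by moving that oxygen to C7 across a C5=C6 alkene, the C5=C6 bond is cut by cross-metathesis, and the C3–C4 bond by carbonyl allylation.
- Enabling feature (chain numbered C1 = ArCH2 to C8): C6–C8 is a plain propyl group, so it can be carried as the allyl system C5=C6–C7(OH) ⇌ C5(OH)–C6=C7. The syn oxygens on C3 and C5 span a chair 1,3-dioxane (O–C3–C4–C5–O closed by a benzylidene carbon) with phenyl, arylethyl and propenyl all equatorial.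
- Forward: dihydroconiferyl alcohol gives the arene and C1–C3, allyl acetate C4–C5, but-3-en-2-ol C6–C8. The chain is joined at C3–C4, then at C5=C6. The only ring, a temporary 1,3-dioxane, closes in the rhenium step.
- Stereochemistry: C3 (S) comes from catalyst-controlled iridium allylation. C5 (R) is relayed from C3 by thermodynamic equilibration into the all-cis benzylidene acetal. The C7 carbinol is used as an epimer mixture because it is erased.

Key step: step 4

Assumption: the (R)-configured bisphosphine on iridium is taken to deliver the allyl group to the Re face of aldehyde 4, which gives the 3S carbinol; if the sense proves opposite, the (S)-ligand is used with no other change.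

**Route**

Step 1
Reactants: 1 3-(4-hydroxy-3-methoxyphenyl)propan-1-ol
Product: 2 3-[4-(benzyloxy)-3-methoxyphenyl]propan-1-ol
Conditions: BnBr, K2CO3, acetone, reflux
Reagents that add atoms: benzyl bromide, BrCc1ccccc1
Why: Williamson etherification: carbonate deprotonates only the phenol (pKa about 10), so benzyl bromide alkylates the phenoxide and leaves the primary alcohol free for step 2.

Step 2
Reactants: 2 3-[4-(benzyloxy)-3-methoxyphenyl]propan-1-ol; 3 allyl acetate
Product: 5 (3S)-1-[4-(benzyloxy)-3-methoxyphenyl]hex-5-en-3-ol, via 3-[4-(benzyloxy)-3-methoxyphenyl]propanal 4 (not isolated)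
Conditions: [Ir(cod)Cl]2 (2.5 mol%), (R)-Cl,MeO-BIPHEP (5 mol%), 4-Cl-3-NO2-C6H3CO2H (10 mol%), Cs2CO3 (20 mol%), 3 (excess), THF, 100 °C, sealed tube
Reagents that add atoms: none
Why: Iridium-catalysed transfer-hydrogenative carbonyl allylation from the alcohol oxidation level (Krische allylation): the cyclometallated iridium C,O-benzoate dehydrogenates 2 to aldehyde 4 and uses the hydride to turn 3 into an allyliridium species, which adds to 4 through a closed chair-like transition state whose Re-face preference, imposed by the (R)-bisphosphine, sets the 3S carbinol.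

Step 3
Reactants: 5 (3S)-1-[4-(benzyloxy)-3-methoxyphenyl]hex-5-en-3-ol; 6 but-3-en-2-ol (racemic)
Product: 7 (3S,5E)-1-[4-(benzyloxy)-3-methoxyphenyl]oct-5-ene-3,7-diol (C7 epimer mixture)
Conditions: Grubbs II (5 mol%), 6 (4 equiv), CH2Cl2, 40 °C
Reagents that add atoms: none
Why: Olefin cross-metathesis of the type I terminal alkene of 5 with an excess of the slower-dimerising secondary allylic alcohol 6 on a second-generation ruthenium carbene should give the E-disubstituted alkene under thermodynamic control, and the uncontrolled C7 carbinol is harmless because step 4 erases it.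

Step 4
Reactants: 7 (3S,5E)-1-[4-(benzyloxy)-3-methoxyphenyl]oct-5-ene-3,7-diol (C7 epimer mixture); 8 benzaldehyde dimethyl acetal
Product: 10 (2S,4S,6S)-4-{2-[4-(benzyloxy)-3-methoxyphenyl]ethyl}-2-phenyl-6-[(1E)-prop-1-en-1-yl]-1,3-dioxane, via (3S,6E)-1-[4-(benzyloxy)-3-methoxyphenyl]oct-6-ene-3,5-diol 9 (not isolated)
Conditions: Re2O7 (5 mol%), 8 (2 equiv), CH2Cl2, 0 °C to rt; Et3N quench
Reagents that add atoms: none
Why: Re2O7 converts the C7 hydroxyl of 7 into an allyl perrhenate, which undergoes a reversible chair-like [3,3] oxygen shift to C5 with migration of the alkene to C6=C7, giving diol 9 as both C5 epimers in equilibrium with 7. The same acidic rhenium species ionises 8 to its O-methyl oxocarbenium ion, which is taken up by the C3 hydroxyl and, after loss of the second methanol, is closed by the C5 hydroxyl in a 6-endo-trig addition to the O3-benzylidene oxocarbenium ion; only a C5 hydroxyl, never the C7 hydroxyl, is 1,3 to C3, so acetal formation pulls the transposition forward. The closest known reaction type is the rhenium(VII)-catalysed 1,3-transposition of δ-hydroxy allylic alcohols with in situ capture of the syn-1,3-diol as its benzylidene acetal. The new carbinol stereocentre at chain C5 (and the acetal carbon) is set under thermodynamic control by the fixed 3S centre: because the sigmatropic shift and the acetal exchange are both reversible, any acetal of the 5-epimer, which must carry an axial substituent, reopens and drains into the chair with phenyl, arylethyl and propenyl all equatorial, which is the syn diol, whichever C7 epimer of 7 enters. The selectivity the step needs is this 2,4,6-cis preference, secured by equilibration; the E geometry of the new alkene is also favoured and is removed anyway in step 5. The non-allylic C3–O bond cannot ionise, so the 3S centre is untouched.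

Step 5
Reactants: 10 (2S,4S,6S)-4-{2-[4-(benzyloxy)-3-methoxyphenyl]ethyl}-2-phenyl-6-[(1E)-prop-1-en-1-yl]-1,3-dioxane
Product: 11 (2R,4S,6R)-4-{2-[4-(benzyloxy)-3-methoxyphenyl]ethyl}-2-phenyl-6-propyl-1,3-dioxane
Conditions: 2-nitrobenzenesulfonylhydrazide (NBSH, excess, in portions), Et3N, CH2Cl2, rt
Reagents that add atoms: none
Why: Diimide generated from NBSH transfers H2 to the isolated E-alkene by a concerted syn hydrogen transfer (diimide reduction), which cannot cleave the benzyl ether, the benzylidene acetal or the allylic C–O bond, and once C5 is no longer allylic it can no longer epimerise.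

Step 6
Reactants: 11 (2R,4S,6R)-4-{2-[4-(benzyloxy)-3-methoxyphenyl]ethyl}-2-phenyl-6-propyl-1,3-dioxane
Product: 12 (3S,5R)-1-[4-(benzyloxy)-3-methoxyphenyl]octane-3,5-diol
Conditions: AcOH–THF–H2O (3:1:1), 50 °C
Reagents that add atoms: none
Why: Acid-catalysed acetal hydrolysis releases benzaldehyde by C–O cleavage at the acetal carbon only, so C3 and C5 keep their configuration and the aryl benzyl ether is inert to aqueous acetic acid.

Step 7
Reactants: 12 (3S,5R)-1-[4-(benzyloxy)-3-methoxyphenyl]octane-3,5-diol
Product: 13 (3S,5R)-1-[4-(benzyloxy)-3-methoxyphenyl]octane-3,5-diyl diacetate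
Conditions: Ac2O, pyridine, DMAP (cat.), CH2Cl2, rt
Reagents that add atoms: acetic anhydride, CC(=O)OC(C)=O
Why: DMAP-catalysed O-acylation of both secondary alcohols with acetic anhydride is routine, and the phenol, still benzylated, cannot compete.

Step 8
Reactants: 13 (3S,5R)-1-[4-(benzyloxy)-3-methoxyphenyl]octane-3,5-diyl diacetate
Product: 14 (3S,5R)-1-(4-hydroxy-3-methoxyphenyl)octane-3,5-diyl diacetate
Conditions: H2 (1 atm), 10% Pd/C, EtOAc, rt
Reagents that add atoms: none
Why: Catalytic hydrogenolysis of the aryl benzyl ether over palladium on carbon frees the phenol with loss of toluene, while the secondary acetates and the unactivated ArCH2 group are not reduced.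

**Compound list**

1 | 3-(4-hydroxy-3-methoxyphenyl)propan-1-ol (dihydroconiferyl alcohol) | COc1cc(CCCO)ccc1O | starting material
2 | 3-[4-(benzyloxy)-3-methoxyphenyl]propan-1-ol | COc1cc(CCCO)ccc1OCc1ccccc1 | intermediate
3 | allyl acetate | C=CCOC(C)=O | starting material
4 | 3-[4-(benzyloxy)-3-methoxyphenyl]propanal (formed and consumed in step 2, not isolated) | COc1cc(CCC=O)ccc1OCc1ccccc1 | intermediate
5 | (3S)-1-[4-(benzyloxy)-3-methoxyphenyl]hex-5-en-3-ol | C=CC[C@H](CCc1ccc(OCc2ccccc2)c(OC)c1)O | intermediate
6 | but-3-en-2-ol (racemic) | CC(O)C=C | starting material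
7 | (3S,5E)-1-[4-(benzyloxy)-3-methoxyphenyl]oct-5-ene-3,7-diol (both C7 epimers) | CC(O)/C=C/C[C@H](CCc1ccc(OCc2ccccc2)c(OC)c1)O | intermediate
8 | benzaldehyde dimethyl acetal | COC(OC)c1ccccc1 | starting material
9 | (3S,6E)-1-[4-(benzyloxy)-3-methoxyphenyl]oct-6-ene-3,5-diol (both C5 epimers, in equilibrium with 7, not isolated) | C/C=C/C(O)C[C@H](CCc1ccc(OCc2ccccc2)c(OC)c1)O | intermediate
10 | (2S,4S,6S)-4-{2-[4-(benzyloxy)-3-methoxyphenyl]ethyl}-2-phenyl-6-[(1E)-prop-1-en-1-yl]-1,3-dioxane (2,4,6-cis) | C/C=C/[C@@H]1C[C@H](CCc2ccc(OCc3ccccc3)c(OC)c2)O[C@H](c2ccccc2)O1 | intermediate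
11 | (2R,4S,6R)-4-{2-[4-(benzyloxy)-3-methoxyphenyl]ethyl}-2-phenyl-6-propyl-1,3-dioxane (2,4,6-cis; the CIP labels at C2 and C6 change on saturation, the geometry does not) | CCC[C@@H]1C[C@H](CCc2ccc(OCc3ccccc3)c(OC)c2)O[C@H](c2ccccc2)O1 | intermediate
12 | (3S,5R)-1-[4-(benzyloxy)-3-methoxyphenyl]octane-3,5-diol | CCC[C@H](C[C@H](CCc1ccc(OCc2ccccc2)c(OC)c1)O)O | intermediate
13 | (3S,5R)-1-[4-(benzyloxy)-3-methoxyphenyl]octane-3,5-diyl diacetate | CCC[C@H](C[C@H](CCc1ccc(OCc2ccccc2)c(OC)c1)OC(C)=O)OC(C)=O | intermediate
14 | (3S,5R)-1-(4-hydroxy-3-methoxyphenyl)octane-3,5-diyl diacetate (CNP0240815.1) | CCC[C@H](C[C@H](CCc1ccc(O)c(OC)c1)OC(C)=O)OC(C)=O | target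

**Step count**

Total: 8 steps. Longest linear sequence: 8 steps (from 1).

**Steps most likely to fail**

Step 4. Ionisation of the allyl perrhenate may outrun acetal capture, leading to elimination or to capture by the C3 hydroxyl or the electron-rich arene. Epimer exchange may also be too slow, so that an acetal with an axial substituent persists. The fallback sets the syn-1,3-diol by electrophile-induced carbonate cyclisation instead. It sets out from 5, which is converted (Boc2O, DMAP, MeCN) into tert-butyl (3S)-1-[4-(benzyloxy)-3-methoxyphenyl]hex-5-en-3-yl carbonate F1. Iodocarbonate cyclisation (IBr, toluene, −80 °C) through the chair with both substituents equatorial should give (4S,6S)-4-{2-[4-(benzyloxy)-3-methoxyphenyl]ethyl}-6-(iodomethyl)-1,3-dioxan-2-one F2. Methanolysis (K2CO3, MeOH, rt) should give (2S)-4-[4-(benzyloxy)-3-methoxyphenyl]-1-[(2S)-oxiran-2-yl]butan-2-ol F3. Copper-catalysed opening of the terminal epoxide (EtMgBr in excess, CuI cat., THF, −40 °C) adds C7–C8 and comes back to the route at 12.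

Step 2. Enantiofacial control may be insufficient, or alcohol dehydrogenation may stall on the electron-rich substrate. The fallback replaces catalytic transfer hydrogenation with stoichiometric reagent control on the isolated aldehyde. It sets out from 2, which is oxidised (Dess–Martin periodinane, CH2Cl2, rt) to aldehyde 4, now isolated. Brown allylboration with (+)-B-allyldiisopinocampheylborane (Et2O, −78 °C; then NaOH, H2O2), which attacks the Re face of unbranched aldehydes, comes back to the route at 5. No compound outside the list is made (entry F0).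

Step 5. Diimide disproportionation may outpace hydrogen transfer to the 1,2-disubstituted alkene, leaving saturation incomplete. The fallback changes the order of the endgame and sets out from 10. Global hydrogenation (H2, Pd(OH)2/C, EtOAc–MeOH, rt) saturates the alkene and cleaves both the benzylidene acetal and the benzyl ether, which should give (3S,5R)-1-(4-hydroxy-3-methoxyphenyl)octane-3,5-diol F4. Peracetylation (Ac2O, pyridine, DMAP) should give (3S,5R)-1-[4-(acetyloxy)-3-methoxyphenyl]octane-3,5-diyl diacetate F5. Chemoselective aminolysis of the aryl acetate alone (pyrrolidine, CH2Cl2, 0 °C) comes back to the route at 14.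

**Further compounds**

F1 | step 4 | tert-butyl (3S)-1-[4-(benzyloxy)-3-methoxyphenyl]hex-5-en-3-yl carbonate | C=CC[C@H](CCc1ccc(OCc2ccccc2)c(OC)c1)OC(=O)OC(C)(C)C
F2 | step 4 | (4S,6S)-4-{2-[4-(benzyloxy)-3-methoxyphenyl]ethyl}-6-(iodomethyl)-1,3-dioxan-2-one | IC[C@@H]1C[C@H](CCc2ccc(OCc3ccccc3)c(OC)c2)OC(=O)O1
F3 | step 4 | (2S)-4-[4-(benzyloxy)-3-methoxyphenyl]-1-[(2S)-oxiran-2-yl]butan-2-ol | C1O[C@H]1C[C@H](CCc1ccc(OCc2ccccc2)c(OC)c1)O
F0 | step 2 | none | none
F4 | step 5 | (3S,5R)-1-(4-hydroxy-3-methoxyphenyl)octane-3,5-diol | CCC[C@H](C[C@H](CCc1ccc(O)c(OC)c1)O)O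
F5 | step 5 | (3S,5R)-1-[4-(acetyloxy)-3-methoxyphenyl]octane-3,5-diyl diacetate | CCC[C@H](C[C@H](CCc1ccc(OC(C)=O)c(OC)c1)OC(C)=O)OC(C)=O
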